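The readings were computed on assumed constants.

A ratio is asked here: E to Z in a flask charged with X, D and J.

all flasks: X 0.050 M; D 0.0475 M
- epsilon: J 0.013 M; run made earlier
- delta: J 0.019 M; run made earlier
- flask: J 0.0250 M; time 2.0 h

| run | time / min | E / % | Z / % |
|---|---|---|---|
| epsilon | 6.00 | 24.3 | 73.6 |
| epsilon | 10.0 | 23.2 | 76.3 |
| epsilon | 15.0 | 23.7 | 76.9 |
| epsilon | 25.0 | 23.9 | 74.5 |
| epsilon | 40.0 | 23.9 | 76.6 |
| epsilon | 80.0 | 24.7 | 75.1 |
| delta | 5.00 | 32.2 | 63.1 |
| delta | 15.0 | 34.7 | 64.9 |
| delta | 25.0 | 32.2 | 64.3 |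
| delta | 40.0 | 31.3 | 65.6 |
| delta | 60.0 | 33.2 | 66.3 |
| delta | 80.0 | 33.7 | 65.6 |

(each reading ± 1 percentage point)

- what was read earlier has a scatter of 1 percentage point, one standard deviation

- ratio of E to Z at 6.0 s
- ratio of E to Z at 3.0 min
- ratio of E to Z at 2.0 h

1. Read the ratio from the runs. Neither column drifts beyond the scatter, so average them. Epsilon gives E 23.9% and Z 75.5%, a ratio of 0.317. Delta gives E 32.9% and Z 65.0%, a ratio of 0.506.

2. Suppose J and D compete, each consumed in proportion to its own concentration. Define the selectivity factor S as ln([J]end/[J]start) over ln([D]end/[D]start), taking the amounts consumed from E and Z. Epsilon gives 1.60 and delta gives 1.74, so take the mean, S = 1.67.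

3. Fold in the charges: on that supposition, N = S[J]start/[D]start is the ratio of E to Z formed at the first instant. For the flask, N = 0.880.

4. Test N on the runs. End ratio over N is 0.693 in epsilon and 0.756 in delta, so one number is not enough. Continue that line in [J]start to the flask: the factor 0.820 gives an end ratio of 0.722. The readings begin at 5.00 min, later than both early times, so they give no ratio for 6.0 s or 3.0 min.

5. The forecast gives 0.77, 0.69 and 0.69, and says “By 3 min it is probably essentially final.” Its end ratio is lower than the one in step 4.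

    X → G (k = 0.660 /min)
    D + G → Z (k = 410 /M/min)
    J + G → E (k = 970 /M/min)
    J → L (k = 0.0540 /min)

6. The flask gives 1.22 at 6.0 s, 0.808 at 3.0 min and 0.717 at 2.0 h, so the ratio at 6.0 s stands above N. L, formed from J by itself, reaches 0.00412 M at 2.00 h. Now raise D to 0.12 M in the neighbouring flask: S[J]start/[D]start becomes 0.348, and that flask gives 0.486 at 6.0 s and 0.366 at 2.0 h.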